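**Plan**

- Retrosynthesis cuts O6–C7 and O21–C20 (two acid-mediated 7-endo epoxide openings), C10=C11 (aldol condensation), C12–CH3 (cuprate addition) and C12–C13 (sp3–sp2 cross-coupling). This leaves a right-half alkyl iodide, an (S)-β-triflyloxy cyclohexenone and 4-methylpent-3-enal.
- Enabling feature: the right cyclohexane (C15, C16, C22–C25) with its C16 methyl, C25 methyl carbinol and C14–C13 chain is ring B plus two side-chain carbons of andrographolide, and O21 sits on C22 where ring-A carbon C4 of the labdane was. Excising ring A leaves an equatorial C22–OH beside a C17–C19 chain that ends in the C19–C20 epoxide with tertiary C20.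
- Forward order: right cyclohexane (chiral pool), then the right oxepane C16–C22/O21 (step 15), then the left cyclohexane joined at C12–C13 (step 25), then the left oxepene C5–C11/O6 (step 30).
- Stereochemistry: C15 and C16 come from andrographolide; C25 from face-selective epoxidation and hydride opening; C22 from a Criegee rearrangement with retention; C2 from (S)-carvone; C12 from cuprate addition anti to the C2 methyl; C5 from a CBS reduction; C8 (and the transient C19) from Shi epoxidation.
- C19 is carried as a silyl ether and oxidised to the ketone only at the end, while C8–OH is masked as an acetate.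

Key step: step 15

Remark on numbering: atoms carry the numbers of the target (C1 is the methyl on C2, then C2–C5, O6, C7–C20, O21, C22–C25). The andrographolide ring-A carbon that is later excised is called C4′. Left-ring building blocks are named with their own ring locants, and the target atom each carbon becomes is given in the Why lines.

**Step 1**
Reactants: 1 andrographolide
Product: 2 andrographolide 3,19-acetonide (labdane locants; the acetal spans the oxygens on C19 and on the C4′ CH2)
Conditions: 2,2-dimethoxypropane, PPTS (cat.), CH2Cl2/acetone, rt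
Reagents that add atoms: 2,2-dimethoxypropane, COC(C)(C)OC
Why: Acid-catalysed transacetalisation ties the cis 1,3-diol of ring A into a six-membered isopropylidene acetal, so that only the side-chain chemistry follows.

**Step 2**
Reactants: 2 andrographolide 3,19-acetonide
Product: 3 8,17-epoxide of 2 (spiro-oxirane on C25)
Conditions: mCPBA, CH2Cl2, 0 °C → rt
Reagents that add atoms: 3-chloroperoxybenzoic acid, OOC(=O)c1cccc(Cl)c1
Why: Prilezhaev epoxidation picks the electron-rich exocyclic methylene over the conjugated alkylidene lactone and should approach anti to the axial C16 methyl, which places the oxirane oxygen on C25 trans to that methyl.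

**Step 3**
Reactants: 3 8,17-epoxide
Product: 4 epoxy aldehyde (side chain cut to C14H2–C13HO)
Conditions: O3, CH2Cl2/MeOH, −78 °C; then Me2S, −78 °C → rt
Reagents that add atoms: ozone, [O-][O+]=O
Why: Ozonolysis with reductive work-up cleaves the remaining alkylidene-lactone double bond and leaves exactly the two linker carbons C14 and C13 on C15.

**Step 4**
Reactants: 4 epoxy aldehyde
Product: 5 C13,C25-diol (ring-A acetonide retained)
Conditions: LiAlH4, THF, 0 °C → reflux; aqueous NaOH work-up
Reagents that add atoms: none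
Why: Hydride reduction takes the aldehyde to the C13 alcohol and opens the spiro-epoxide by SN2 attack at its CH2, which should give the tertiary C25 alcohol with the new methyl axial and cis to the C16 methyl (25S).

**Step 5**
Reactants: 5 C13,C25-diol
Product: 6 C13 benzyl ether
Conditions: NaH, BnBr, Bu4NI (cat.), THF/DMF, 0 °C → rt
Reagents that add atoms: benzyl bromide, BrCc1ccccc1
Why: Williamson etherification of the primary alkoxide is far faster than that of the hindered tertiary C25 alkoxide, so only C13–OH should be benzylated.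

**Step 6**
Reactants: 6 C13 benzyl ether
Product: 7 ring-A diol (C19–OH and C4′–CH2OH free)
Conditions: AcOH/THF/H2O (3:1:1), 40 °C
Reagents that add atoms: none
Why: Acid hydrolysis of the isopropylidene acetal frees the ring-A 1,3-diol while the benzyl ether and the tertiary alcohol stay.

**Step 7**
Reactants: 7 ring-A diol
Product: 8 primary tosylate (C4′–CH2OTs)
Conditions: TsCl, pyridine, DMAP (cat.), 0 °C → rt
Reagents that add atoms: 4-toluenesulfonyl chloride, Cc1ccc(cc1)S(Cl)(=O)=O
Why: Sulfonylation should distinguish the primary CH2OH from the hindered secondary C19–OH and the tertiary C25–OH.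

**Step 8**
Reactants: 8 primary tosylate
Product: 9 C19 ketone tosylate
Conditions: Dess–Martin periodinane, CH2Cl2, rt
Reagents that add atoms: none
Why: Dess–Martin oxidation of the secondary alcohol gives a β-tosyloxy ketone that cannot eliminate because C4′ carries no hydrogen.

**Step 9**
Reactants: 9 C19 ketone tosylate
Product: 10 seco methyl ester (CO2Me at C19 and isopropenyl on C22)
Conditions: NaOMe, MeOH, 0 °C → rt
Reagents that add atoms: sodium methoxide, [Na+].C[O-]
Why: Grob-type (retro-Claisen) fragmentation, in which methoxide adds to the C19 ketone and the tetrahedral alkoxide expels tosylate with cleavage of the C19–C4′ bond, opens ring A without touching any stereocentre but C4′.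

**Step 10**
Reactants: 10 seco methyl ester
Product: 12 C22 acetate methyl ester, via α-methoxy hydroperoxide 11 (not isolated)
Conditions: O3, CH2Cl2/MeOH, −78 °C; then Ac2O, Et3N, DMAP (cat.), CH2Cl2, 0 → 40 °C
Reagents that add atoms: ozone, [O-][O+]=O; methanol, CO
Why: Ozonolysis in methanol followed by Criegee rearrangement of the derived peracetate moves C22 from carbon to oxygen with retention, so the C22–O bond takes the place of the former C22–C4′ bond (22S) and C4′ leaves as the acetyl group.

**Step 11**
Reactants: 12 C22 acetate methyl ester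
Product: 14 trans-fused δ-lactone (C22–O–C19=O), via hydroxy ester 13 (not isolated)
Conditions: K2CO3, MeOH, rt; then PPTS (cat.), CH2Cl2, rt
Reagents that add atoms: none
Why: Base-catalysed methanolysis frees the equatorial C22 hydroxyl, which should lactonise onto the C19 ester under mild acid to the six-membered lactone.

**Step 12**
Reactants: 14 δ-lactone
Product: 15 lactol
Conditions: DIBAL-H, CH2Cl2, −78 °C; Rochelle salt
Reagents that add atoms: none
Why: DIBAL-H reduction of a lactone stops at the lactol because the tetrahedral aluminate is stable at −78 °C.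

**Step 13**
Reactants: 15 lactol; 16 isopropyltriphenylphosphonium iodide
Product: 18 hydroxy alkene (C19=C20 with C22–OH free), via isopropylidenetriphenylphosphorane 17 (not isolated)
Conditions: 16, n-BuLi, THF, 0 °C; then 15, 0 °C → rt
Reagents that add atoms: none
Why: Wittig olefination of the open hydroxy-aldehyde form of the lactol with the non-stabilised ylide installs C20 with its two methyls and frees C22–OH.

**Step 14**
Reactants: 18 hydroxy alkene
Product: 19 (19S)-epoxy diol (seco-oxepane)
Conditions: L-fructose-derived (ent) Shi ketone (0.3 equiv), Oxone, K2CO3, Bu4NHSO4, MeCN/CH2(OMe)2/aq. borate buffer, 0 °C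
Reagents that add atoms: Oxone (potassium peroxymonosulfate), [K+].[O-]S(=O)(=O)OO
Why: Shi epoxidation through a spiro dioxirane transition state should give the (19S)-epoxide, which only serves to keep later intermediates single diastereomers because C19 ends as a ketone.

**Step 15**
Reactants: 19 (19S)-epoxy diol
Product: 20 trans-fused 3-hydroxy-2,2-dimethyloxepane on the right cyclohexane
Conditions: CSA (0.1 equiv), CH2Cl2, 0 °C
Reagents that add atoms: none
Why: Camphorsulfonic acid protonates the oxirane, positive charge builds on the tertiary C20 as its C–O bond lengthens, and the C22 hydroxyl attacks C20 from the rear to form O21–C20. The closest known reaction type is the acid-mediated endo-selective cyclisation of hydroxy epoxides with a trisubstituted oxirane to 2,2-dimethyl-3-hydroxyoxepanes. The oxepane ring (C16–C22 with O21) closes in the 7-endo-tet mode. No stereocentre is created, since the C19–O bond is not broken and C20 is not stereogenic. The step needs 7-endo over 6-exo selectivity (attack at C19 would give a tetrahydropyran); the cation-stabilising tertiary C20 secures it electronically, and the equatorial C22–O and C16–C17 bonds on the chair let the seven-membered ring form trans-fused without strain.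

**Step 16**
Reactants: 20 oxepane diol
Product: 21 C19,C25-bis(triethylsilyl) ether
Conditions: TESOTf, 2,6-lutidine, CH2Cl2, −78 → 0 °C
Reagents that add atoms: triethylsilyl trifluoromethanesulfonate, CC[Si](CC)(CC)OS(=O)(=O)C(F)(F)F
Why: Silylation with the triflate covers the secondary C19 and the hindered tertiary C25 hydroxyls, the latter because a free C25–OH would close a tetrahydrofuran onto C13 once C13 is activated.

**Step 17**
Reactants: 21 bis(triethylsilyl) ether
Product: 22 C13 alcohol
Conditions: H2 (1 atm), Pd/C, EtOAc, rt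
Reagents that add atoms: none
Why: Hydrogenolysis cleaves the benzyl C–O bond and should leave silyl ethers and the oxepane untouched in a non-protic solvent.

**Step 18**
Reactants: 22 C13 alcohol
Product: 23 C13 iodide
Conditions: I2, PPh3, imidazole, CH2Cl2, 0 °C → rt
Reagents that add atoms: iodine, II
Why: Appel-type iodination converts the primary alcohol through its alkoxyphosphonium salt into the iodide by SN2 displacement.

**Step 19**
Reactants: 24 (S)-(+)-carvone
Product: 25 (2S,5S)-dihydrocarvone
Conditions: L-Selectride, THF, −78 °C; then MeOH, −78 °C → rt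
Reagents that add atoms: none
Why: Conjugate hydride reduction followed by equilibration of the α-centre by the methoxide formed on quenching should place the methyl (later on C2) equatorial and trans to the isopropenyl group, and any cis epimer remains a separable diastereomer up to alcohol 30.

**Step 20**
Reactants: 25 (2S,5S)-dihydrocarvone
Product: 27 (3S,6S)-6-methyl-3-(prop-1-en-2-yl)cyclohex-1-en-1-yl triflate, via lithium enolate 26 (not isolated)
Conditions: LDA, THF, −78 °C; then PhNTf2, −78 → 0 °C
Reagents that add atoms: N-phenylbis(trifluoromethanesulfonimide), O=S(=O)(N(c1ccccc1)S(=O)(=O)C(F)(F)F)C(F)(F)F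
Why: Kinetic deprotonation at the unsubstituted α-CH2 (later C11) and O-triflation give the less substituted enol triflate, which locks the methyl-bearing stereocentre (later C2) against epimerisation.

**Step 21**
Reactants: 27 enol triflate
Product: 29 (3S,6S)-3-acetoxy-6-methylcyclohex-1-en-1-yl triflate, via methoxy hydroperoxide 28 (not isolated)
Conditions: O3, CH2Cl2/MeOH, −78 °C (Sudan III end point); then Ac2O, Et3N, DMAP (cat.), CH2Cl2, 0 °C → rt
Reagents that add atoms: ozone, [O-][O+]=O; methanol, CO
Why: Ozone should attack the electron-rich isopropenyl group in preference to the electron-poor enol triflate, and Criegee rearrangement of the peracetate turns it into the allylic acetate on the carbon that becomes C5.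

**Step 22**
Reactants: 29 allylic acetate
Product: 30 (3S,6S)-3-hydroxy-6-methylcyclohex-1-en-1-yl triflate
Conditions: DIBAL-H, CH2Cl2, −78 °C; Rochelle salt
Reagents that add atoms: none
Why: Reductive ester cleavage with DIBAL-H removes the acetate without the alkoxide conditions that could attack the vinyl triflate.

**Step 23**
Reactants: 30 allylic alcohol
Product: 31 (S)-6-methyl-3-oxocyclohex-1-en-1-yl triflate
Conditions: Dess–Martin periodinane, CH2Cl2, 0 °C → rt
Reagents that add atoms: none
Why: Dess–Martin oxidation of the allylic alcohol gives the β-triflyloxy enone, a vinylogous acyl triflate activated for cross-coupling, with the (S)-methyl centre (later C2) as its only stereocentre.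

**Step 24**
Reactants: 32 4-methylpent-3-en-1-ol
Product: 33 4-methylpent-3-enal
Conditions: Dess–Martin periodinane, pyridine, CH2Cl2, 0 °C; used at once
Reagents that add atoms: none
Why: Buffered Dess–Martin oxidation should give the β,γ-unsaturated aldehyde without migration of the double bond into conjugation.

**Step 25**
Reactants: 23 C13 iodide; 31 (S)-triflyloxy enone
Product: 35 coupled enone (C13 on C12 of the 4-methylcyclohex-2-enone), via alkylzinc iodide 34 (not isolated)
Conditions: Zn dust (activated with BrCH2CH2Br and TMSCl), LiCl, THF, 40 °C; then 31, Pd(dppf)Cl2 (5 mol%), THF, rt → 50 °C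
Reagents that add atoms: none
Why: Negishi coupling, in which zinc inserts into the primary C–I bond and palladium joins C13 to C12 after oxidative addition into the activated C–OTf bond, tolerates the silyl ethers and the enone.

**Step 26**
Reactants: 35 coupled enone; 33 4-methylpent-3-enal
Product: 37 aldol (mixture at C10 and C11), via lithium enolate 36 (not isolated)
Conditions: Me2CuLi (from CuI and MeLi), Et2O, −40 → 0 °C; then 33, THF, −78 °C; aqueous work-up
Reagents that add atoms: lithium dimethylcuprate, [Li+].C[Cu-]C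
Why: Tandem cuprate conjugate addition and aldol reaction, in which methyl should add axially to C12 anti to the C2 methyl that A(1,2) strain holds pseudoaxial (12S, the two methyls trans) and the regiodefined C11 enolate is trapped by the aldehyde.

**Step 27**
Reactants: 37 aldol
Product: 39 (Z)-dienone (C10=C11 exocyclic enone), via mesylate 38 (not isolated)
Conditions: MsCl, Et3N, CH2Cl2, 0 °C; then DBU, 0 °C → rt
Reagents that add atoms: none
Why: Mesylation and E1cB elimination erase the C10 and C11 centres, and the Z geometry (C9 syn to the carbonyl) is expected because the E isomer would suffer A(1,3) strain against the quaternary C12.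

**Step 28**
Reactants: 39 (Z)-dienone
Product: 40 (8S)-epoxy enone
Conditions: L-fructose-derived (ent) Shi ketone (0.3 equiv), Oxone, K2CO3, Bu4NHSO4, MeCN/CH2(OMe)2/aq. borate buffer, 0 °C
Reagents that add atoms: Oxone (potassium peroxymonosulfate), [K+].[O-]S(=O)(=O)OO
Why: Shi epoxidation with the electrophilic dioxirane should oxidise the electron-rich C7=C8 bond and not the enone double bond, and the L-series ketone should deliver the (8S)-epoxide.

**Step 29**
Reactants: 40 (8S)-epoxy enone
Product: 41 (5S)-allylic alcohol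
Conditions: (R)-Me-CBS oxazaborolidine (0.5 equiv), catecholborane, toluene, −78 °C; aq. NaOH work-up
Reagents that add atoms: none
Why: Corey–Bakshi–Shibata reduction, in which the (R)-oxazaborolidine binds the ketone with the alkylidene-bearing C11 side as the large group, should deliver hydride under catalyst control to give the (5S)-alcohol, with the epoxide and silyl ethers inert at −78 °C.

**Step 30**
Reactants: 41 (5S)-allylic alcohol
Product: 43 C8 acetate of the oxepene, via oxepene alcohol 42 (not isolated)
Conditions: CSA (0.1 equiv), CH2Cl2, 0 °C; then pyridine, Ac2O, DMAP (cat.), 0 °C → rt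
Reagents that add atoms: acetic anhydride, CC(=O)OC(C)=O
Why: Acid-catalysed 7-endo epoxide opening by the C5 hydroxyl at the tertiary C7 closes the oxepene with C8 keeping its configuration, and acetylation in the same flask masks the new C8 hydroxyl before C19 is oxidised.

**Step 31**
Reactants: 43 C8 acetate bis(triethylsilyl) ether
Product: 44 C8 acetate C19,C25-diol
Conditions: HF·pyridine, pyridine, THF, 0 °C → rt
Reagents that add atoms: none
Why: Fluoride-mediated desilylation removes both triethylsilyl ethers and leaves the acetate and the allylic ether.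

**Step 32**
Reactants: 44 C8 acetate C19,C25-diol
Product: 45 C8 acetate C19 ketone
Conditions: Dess–Martin periodinane, pyridine, CH2Cl2, rt
Reagents that add atoms: none
Why: Dess–Martin oxidation converts the only free secondary alcohol, C19–OH, into the ketone, since the tertiary C25–OH cannot be oxidised.

**Step 33**
Reactants: 45 C8 acetate C19 ketone
Product: 46 Sodwanone S
Conditions: K2CO3, MeOH, rt
Reagents that add atoms: none
Why: Base-catalysed methanolysis (transesterification) removes the acetate and frees C8–OH without affecting the ketone, which has no stereocentre at its α-positions.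

**Compound list**

1 | andrographolide | C[C@@]12CC[C@H]([C@@]([C@H]1CCC(=C)[C@H]2C/C=C/3\[C@@H](COC3=O)O)(C)CO)O | starting material
2 | andrographolide 3,19-acetonide | C[C@@]12CC[C@H]([C@@]([C@H]1CCC(=C)[C@H]2C/C=C/3\[C@@H](COC3=O)O)(C)COC4(C)C)O4 | intermediate
3 | 8,17-epoxide of 2 (oxirane oxygen on C25 anti to the C16 methyl) | C[C@@]12CC[C@H]([C@@]([C@H]1CC[C@@]5(CO5)[C@H]2C/C=C/3\[C@@H](COC3=O)O)(C)COC4(C)C)O4 | intermediate
4 | epoxy aldehyde (C13 aldehyde, spiro-oxirane on C25, ring-A acetonide) | C[C@@]12CC[C@H]([C@@]([C@H]1CC[C@@]5(CO5)[C@H]2CC=O)(C)COC4(C)C)O4 | intermediate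
5 | C13,C25-diol with ring-A acetonide (25S) | C[C@@]12CC[C@H]([C@@]([C@H]1CC[C@](C)(O)[C@H]2CCO)(C)COC4(C)C)O4 | intermediate
6 | C13 benzyl ether of 5 | C[C@@]12CC[C@H]([C@@]([C@H]1CC[C@](C)(O)[C@H]2CCOCc3ccccc3)(C)COC4(C)C)O4 | intermediate
7 | ring-A diol (C19–OH, C4′–CH2OH), C13 benzyl ether, C25–OH | C[C@@]12CC[C@H]([C@@]([C@H]1CC[C@](C)(O)[C@H]2CCOCc3ccccc3)(C)CO)O | intermediate
8 | C4′–CH2 tosylate of 7 | C[C@@]12CC[C@H]([C@@]([C@H]1CC[C@](C)(O)[C@H]2CCOCc3ccccc3)(C)COS(=O)(=O)c3ccc(C)cc3)O | intermediate
9 | C19 ketone tosylate | C[C@@]12CCC(=O)[C@@]([C@H]1CC[C@](C)(O)[C@H]2CCOCc3ccccc3)(C)COS(=O)(=O)c3ccc(C)cc3 | intermediate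
10 | seco methyl ester (C19 CO2Me, isopropenyl on C22, C13 benzyl ether, C25–OH) | O(Cc1ccccc1)CC[C@H]1[C@](C)(CCC(=O)OC)[C@@H](C(C)=C)CC[C@]1(C)O | intermediate
11 | α-methoxy hydroperoxide from the isopropenyl group (formed in the flask) | O(Cc1ccccc1)CC[C@H]1[C@](C)(CCC(=O)OC)[C@@H](C(C)(OC)OO)CC[C@]1(C)O | intermediate
12 | (22S)-C22 acetate methyl ester | O(Cc1ccccc1)CC[C@H]1[C@](C)(CCC(=O)OC)[C@@H](OC(C)=O)CC[C@]1(C)O | intermediate
13 | C22-hydroxy methyl ester (formed in the flask) | O(Cc1ccccc1)CC[C@H]1[C@](C)(CCC(=O)OC)[C@@H](O)CC[C@]1(C)O | intermediate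
14 | trans-fused δ-lactone (C22–O–C19=O) | O(Cc1ccccc1)CC[C@H]1[C@]2(C)CCC(=O)O[C@H]2CC[C@]1(C)O | intermediate
15 | lactol (C19 hemiacetal, both anomers) | O(Cc1ccccc1)CC[C@H]1[C@]2(C)CCC(O)O[C@H]2CC[C@]1(C)O | intermediate
16 | isopropyltriphenylphosphonium iodide | CC(C)[P+](c1ccccc1)(c1ccccc1)c1ccccc1.[I-] | starting material
17 | isopropylidenetriphenylphosphorane (formed in the flask) | CC(C)=P(c1ccccc1)(c1ccccc1)c1ccccc1 | intermediate
18 | (15S,16S,22S,25S)-hydroxy alkene (C19=C20, C22–OH, C25–OH, C13 benzyl ether) | O(Cc1ccccc1)CC[C@H]1[C@](C)(CCC=C(C)C)[C@@H](O)CC[C@]1(C)O | intermediate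
19 | (19S)-seco-oxepane epoxy diol, C13 benzyl ether | O(Cc1ccccc1)CC[C@H]1[C@](C)(CC[C@@H]2OC2(C)C)[C@@H](O)CC[C@]1(C)O | intermediate
20 | trans-fused (19S)-3-hydroxy-2,2-dimethyloxepane on the right cyclohexane, C13 benzyl ether | O(Cc1ccccc1)CC[C@H]1[C@]2(C)CC[C@H](O)C(C)(C)O[C@H]2CC[C@]1(C)O | intermediate
21 | C19,C25-bis(triethylsilyl) ether of 20 | O(Cc1ccccc1)CC[C@H]1[C@]2(C)CC[C@H](O[Si](CC)(CC)CC)C(C)(C)O[C@H]2CC[C@]1(C)O[Si](CC)(CC)CC | intermediate
22 | C13 alcohol | OCC[C@H]1[C@]2(C)CC[C@H](O[Si](CC)(CC)CC)C(C)(C)O[C@H]2CC[C@]1(C)O[Si](CC)(CC)CC | intermediate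
23 | C13 iodide | ICC[C@H]1[C@]2(C)CC[C@H](O[Si](CC)(CC)CC)C(C)(C)O[C@H]2CC[C@]1(C)O[Si](CC)(CC)CC | intermediate
24 | (S)-(+)-carvone | CC1=CC[C@@H](CC1=O)C(C)=C | starting material
25 | (2S,5S)-dihydrocarvone | C[C@H]1CC[C@@H](CC1=O)C(C)=C | intermediate
26 | kinetic lithium enolate of 25 (formed in the flask) | C[C@H]1CC[C@@H](C=C1O[Li])C(C)=C | intermediate
27 | (3S,6S)-6-methyl-3-(prop-1-en-2-yl)cyclohex-1-en-1-yl trifluoromethanesulfonate | C[C@H]1CC[C@@H](C=C1OS(=O)(=O)C(F)(F)F)C(C)=C | intermediate
28 | methoxy hydroperoxide from 27 (formed in the flask) | C[C@H]1CC[C@@H](C=C1OS(=O)(=O)C(F)(F)F)C(C)(OC)OO | intermediate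
29 | (3S,6S)-3-acetoxy-6-methylcyclohex-1-en-1-yl trifluoromethanesulfonate | C[C@H]1CC[C@@H](C=C1OS(=O)(=O)C(F)(F)F)OC(C)=O | intermediate
30 | (3S,6S)-3-hydroxy-6-methylcyclohex-1-en-1-yl trifluoromethanesulfonate | C[C@H]1CC[C@@H](C=C1OS(=O)(=O)C(F)(F)F)O | intermediate
31 | (S)-6-methyl-3-oxocyclohex-1-en-1-yl trifluoromethanesulfonate | C[C@H]1CCC(=O)C=C1OS(=O)(=O)C(F)(F)F | intermediate
32 | 4-methylpent-3-en-1-ol | CC(C)=CCCO | starting material
33 | 4-methylpent-3-enal | CC(C)=CCC=O | intermediate
34 | C13 alkylzinc iodide (formed in the flask) | I[Zn]CC[C@H]1[C@]2(C)CC[C@H](O[Si](CC)(CC)CC)C(C)(C)O[C@H]2CC[C@]1(C)O[Si](CC)(CC)CC | intermediate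
35 | coupled enone (C5 ketone, C11=C12, (2S)-methyl) | C[C@H]1CCC(=O)C=C1CC[C@H]1[C@]2(C)CC[C@H](O[Si](CC)(CC)CC)C(C)(C)O[C@H]2CC[C@]1(C)O[Si](CC)(CC)CC | intermediate
36 | lithium enolate (C5–OLi, C5=C11, (12S)-quaternary centre; formed in the flask) | C[C@H]1CCC(O[Li])=C[C@@]1(C)CC[C@H]1[C@]2(C)CC[C@H](O[Si](CC)(CC)CC)C(C)(C)O[C@H]2CC[C@]1(C)O[Si](CC)(CC)CC | intermediate
37 | aldol (C10 carbinol, mixture at C10 and C11) | C[C@H]1CCC(=O)C(C(O)CC=C(C)C)[C@@]1(C)CC[C@H]1[C@]2(C)CC[C@H](O[Si](CC)(CC)CC)C(C)(C)O[C@H]2CC[C@]1(C)O[Si](CC)(CC)CC | intermediate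
38 | C10 mesylate of 37 (formed in the flask) | C[C@H]1CCC(=O)C(C(OS(C)(=O)=O)CC=C(C)C)[C@@]1(C)CC[C@H]1[C@]2(C)CC[C@H](O[Si](CC)(CC)CC)C(C)(C)O[C@H]2CC[C@]1(C)O[Si](CC)(CC)CC | intermediate
39 | (Z)-dienone (C10=C11 enone, C7=C8 alkene) | C[C@H]1CCC(=O)/C(=C\CC=C(C)C)[C@@]1(C)CC[C@H]1[C@]2(C)CC[C@H](O[Si](CC)(CC)CC)C(C)(C)O[C@H]2CC[C@]1(C)O[Si](CC)(CC)CC | intermediate
40 | (8S)-epoxy enone | C[C@H]1CCC(=O)/C(=C\C[C@@H]2OC2(C)C)[C@@]1(C)CC[C@H]1[C@]2(C)CC[C@H](O[Si](CC)(CC)CC)C(C)(C)O[C@H]2CC[C@]1(C)O[Si](CC)(CC)CC | intermediate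
41 | (5S,8S)-epoxy allylic alcohol | C[C@H]1CC[C@H](O)/C(=C\C[C@@H]2OC2(C)C)[C@@]1(C)CC[C@H]1[C@]2(C)CC[C@H](O[Si](CC)(CC)CC)C(C)(C)O[C@H]2CC[C@]1(C)O[Si](CC)(CC)CC | intermediate
42 | oxepene alcohol (C8–OH; formed in the flask) | C[C@H]1CC[C@@H]2OC(C)(C)[C@@H](O)CC=C2[C@@]1(C)CC[C@H]1[C@]2(C)CC[C@H](O[Si](CC)(CC)CC)C(C)(C)O[C@H]2CC[C@]1(C)O[Si](CC)(CC)CC | intermediate
43 | C8 acetate, C19,C25-bis(triethylsilyl) ether | C[C@H]1CC[C@@H]2OC(C)(C)[C@@H](OC(C)=O)CC=C2[C@@]1(C)CC[C@H]1[C@]2(C)CC[C@H](O[Si](CC)(CC)CC)C(C)(C)O[C@H]2CC[C@]1(C)O[Si](CC)(CC)CC | intermediate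
44 | C8 acetate, C19,C25-diol | C[C@H]1CC[C@@H]2OC(C)(C)[C@@H](OC(C)=O)CC=C2[C@@]1(C)CC[C@H]1[C@]2(C)CC[C@H](O)C(C)(C)O[C@H]2CC[C@]1(C)O | intermediate
45 | C8 acetate, C19 ketone | C[C@H]1CC[C@@H]2OC(C)(C)[C@@H](OC(C)=O)CC=C2[C@@]1(C)CC[C@H]1[C@]2(C)CCC(=O)C(C)(C)O[C@H]2CC[C@]1(C)O | intermediate
46 | Sodwanone S | C[C@H]1CC[C@@H]2OC(C)(C)[C@@H](O)CC=C2[C@@]1(C)CC[C@H]1[C@]2(C)CCC(=O)C(C)(C)O[C@H]2CC[C@]1(C)O | target

**Step count and risks**

Total step count: 33
Longest linear sequence: 27 steps (steps 1–18, then 25–33, from andrographolide)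

Steps most likely to fail:

Step 29. Hydride transfer to the C5 carbonyl may show poor facial selectivity: both half-chair conformers of the enone carry an axial group on the quaternary C12, so the substrate's own preference is uncertain and may oppose the catalyst. The fallback sets out from 40 and accepts that preference. Luche reduction (NaBH4, CeCl3·7H2O, MeOH, −78 °C) would give the (5R)-allylic alcohol F1. Mitsunobu inversion (4-nitrobenzoic acid, PPh3, DIAD, toluene, 0 °C) would then give the (5S)-4-nitrobenzoate F2, and methanolysis (K2CO3, MeOH) comes back to the route at 41.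

Step 27. During the base-mediated elimination the isolated C7=C8 double bond may migrate into conjugation with the new enone, because the C9 hydrogens are doubly allylic. The fallback sets out from 37 and removes the 1,4-diene before any enone exists. Shi epoxidation of the only alkene, under the conditions of step 28, would give the epoxy aldol F3. Mesylation (MsCl, Et3N, CH2Cl2, −20 → 0 °C) would give the mesylate F4, which should eliminate with triethylamine alone and come back to the route at 40.

Step 26. Proton transfer from the enolisable aldehyde to the hindered C11 enolate may outrun C–C bond formation, and the conjugate addition may be slow without activation. The fallback sets out from 35 and separates the two events. Me2CuLi with TMSCl (THF, −78 °C) would give the trimethylsilyl enol ether F5, which is isolated. A Mukaiyama aldol reaction with 33 (BF3·OEt2, CH2Cl2, −78 °C) then comes back to the route at 37.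

**Further compounds**

F1 | step 29 | (5R,8S)-epoxy allylic alcohol (C5 epimer of 41) | C[C@H]1CC[C@@H](O)/C(=C\C[C@@H]2OC2(C)C)[C@@]1(C)CC[C@H]1[C@]2(C)CC[C@H](O[Si](CC)(CC)CC)C(C)(C)O[C@H]2CC[C@]1(C)O[Si](CC)(CC)CC
F2 | step 29 | (5S)-4-nitrobenzoate of 41 | C[C@H]1CC[C@H](OC(=O)c2ccc(cc2)[N+](=O)[O-])/C(=C\C[C@@H]2OC2(C)C)[C@@]1(C)CC[C@H]1[C@]2(C)CC[C@H](O[Si](CC)(CC)CC)C(C)(C)O[C@H]2CC[C@]1(C)O[Si](CC)(CC)CC
F3 | step 27 | (8S)-epoxy aldol (epoxide of 37) | C[C@H]1CCC(=O)C(C(O)C[C@@H]2OC2(C)C)[C@@]1(C)CC[C@H]1[C@]2(C)CC[C@H](O[Si](CC)(CC)CC)C(C)(C)O[C@H]2CC[C@]1(C)O[Si](CC)(CC)CC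
F4 | step 27 | C10 mesylate of F3 | C[C@H]1CCC(=O)C(C(OS(C)(=O)=O)C[C@@H]2OC2(C)C)[C@@]1(C)CC[C@H]1[C@]2(C)CC[C@H](O[Si](CC)(CC)CC)C(C)(C)O[C@H]2CC[C@]1(C)O[Si](CC)(CC)CC
F5 | step 26 | trimethylsilyl enol ether (C5–OTMS, C5=C11, 12S) | C[C@H]1CCC(O[Si](C)(C)C)=C[C@@]1(C)CC[C@H]1[C@]2(C)CC[C@H](O[Si](CC)(CC)CC)C(C)(C)O[C@H]2CC[C@]1(C)O[Si](CC)(CC)CC
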